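## Retrosynthetic overview

1. Last bond C1–C10: ring-closing Ni/Cr-catalysed Nozaki–Hiyama–Kishi coupling of iodoalkene–aldehyde 31 closes the ten-membered ring and sets C1.
2. Fragment union C5–C6: Pd-catalysed enantioselective γ-alkenylation of silyloxyfuran 24 with Z-alkenyl iodide 11 sets C6.
3. West fragment 11 (C1–C5, C15): Noyori reduction of an ynone sets C3; Cu-catalysed anti-carbomagnesiation/iodination sets the Z-C4=C5 alkene.
4. East fragment 24 (C6–C14): Cu-catalysed carbomagnesiation/iodination of butynediol, then Pd-catalysed carbonylative lactonisation.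
5. Ring order: butenolide first (step 11), ten-membered carbocycle last (step 20).

Numbering: germacrane numbering of the target is used throughout (C1 carbinol, C3 acetoxy carbon, C4=C5 alkene with C15 methyl, C6 lactone carbinol, C7=C11 butenolide alkene, C12 carbonyl, C13 CH2OAc, C10=C14 methylene); the target is (1R,3S,6R,4Z).

Assumption: the hand of the chiral ligand named in step 20 is the one expected to give the stated configuration; both enantiomers are available, so the mirror-image ligand is used if a test run shows the opposite sense. Both enantiomers of the step 15 ligand are also available, and a test run settles the choice.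

## Route

**Step 1**
Reactants: 1 methyl 3-hydroxypropanoate
Product: 2 methyl 3-[(tert-butyldiphenylsilyl)oxy]propanoate
Conditions: TBDPSCl, imidazole, CH2Cl2, 0 °C → rt
Reagents that add atoms: tert-butyl(chloro)diphenylsilane, CC(C)(C)[Si](Cl)(c1ccccc1)c1ccccc1
Why: Imidazole-promoted silyl ether formation on a primary alcohol; TBDPS is chosen because it survives the Grignard, acid and haloborane steps and is removed last.

**Step 2**
Reactants: 2 methyl 3-[(tert-butyldiphenylsilyl)oxy]propanoate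
Product: 3 3-[(tert-butyldiphenylsilyl)oxy]-N-methoxy-N-methylpropanamide
Conditions: MeNH(OMe)·HCl, i-PrMgCl, THF, –20 → 0 °C
Reagents that add atoms: N,O-dimethylhydroxylamine hydrochloride, CNOC.Cl
Why: Weinreb amide formation from an ester with the chloromagnesium amide made in the flask, cold enough to avoid β-elimination of the silyloxy group.

**Step 3**
Reactants: 3 3-[(tert-butyldiphenylsilyl)oxy]-N-methoxy-N-methylpropanamide; 4 ethynyltrimethylsilane
Product: 6 5-[(tert-butyldiphenylsilyl)oxy]-1-(trimethylsilyl)pent-1-yn-3-one, via lithium (trimethylsilyl)acetylide 5 (not isolated)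
Conditions: 4, n-BuLi, THF, –78 °C; then 3, –78 → 0 °C; aq. NH4Cl
Reagents that add atoms: none
Why: Weinreb ketone synthesis, in which the acetylide acylates once and the ynone is released only on work-up.

**Step 4**
Reactants: 6 5-[(tert-butyldiphenylsilyl)oxy]-1-(trimethylsilyl)pent-1-yn-3-one
Product: 7 (S)-5-[(tert-butyldiphenylsilyl)oxy]-1-(trimethylsilyl)pent-1-yn-3-ol
Conditions: Ru[(S,S)-TsDPEN](p-cymene) (amido complex, 1 mol %), i-PrOH, rt
Reagents that add atoms: none
Why: Noyori asymmetric transfer hydrogenation of an ynone, in which the (S,S)-catalyst delivers hydride to the face that gives the (S)-propargylic alcohol (C3), the alkynyl group taking the place of the aryl group in the usual transition state.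

**Step 5**
Reactants: 7 (S)-5-[(tert-butyldiphenylsilyl)oxy]-1-(trimethylsilyl)pent-1-yn-3-ol
Product: 8 (S)-5-[(tert-butyldiphenylsilyl)oxy]pent-1-yn-3-ol
Conditions: K2CO3 (0.3 equiv), MeOH, 0 °C → rt
Reagents that add atoms: none
Why: Base-catalysed methanolysis of the alkynyl C–Si bond, which leaves the TBDPS ether and the carbinol centre untouched.

**Step 6**
Reactants: 8 (S)-5-[(tert-butyldiphenylsilyl)oxy]pent-1-yn-3-ol
Product: 10 (S,Z)-5-[(tert-butyldiphenylsilyl)oxy]-1-iodo-2-methylpent-1-en-3-ol, via alkenylmagnesium alkoxide 9 (not isolated)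
Conditions: MeMgBr (3 equiv), CuI (15 mol %), THF/Et2O, –10 °C → rt; then I2, –78 → 0 °C
Reagents that add atoms: methylmagnesium bromide, C[Mg]Br; iodine, II
Why: Copper-catalysed alkoxide-directed anti-carbomagnesiation of a propargylic alcohol (Duboudin–Jousseaume reaction) puts methyl on the proximal carbon and magnesium on the terminal carbon trans to it, and iodinolysis with retention gives the Z-iodoalkene without touching C3.

**Step 7**
Reactants: 10 (S,Z)-5-[(tert-butyldiphenylsilyl)oxy]-1-iodo-2-methylpent-1-en-3-ol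
Product: 11 tert-butyl{[(3S,4Z)-5-iodo-4-methyl-3-[(triethylsilyl)oxy]pent-4-en-1-yl]oxy}diphenylsilane (west fragment)
Conditions: TESCl, imidazole, CH2Cl2, 0 °C
Reagents that add atoms: chlorotriethylsilane, CC[Si](Cl)(CC)CC
Why: Standard silylation of the secondary allylic alcohol with a group that mild acid later removes in the presence of TBDPS.

**Step 8**
Reactants: 12 but-3-yn-1-ol
Product: 14 4-(trimethylsilyl)but-3-yn-1-ol, via bis-silylated butynol 13 (not isolated)
Conditions: n-BuLi (2.1 equiv), THF, –78 °C; TMSCl (2.2 equiv), –78 °C → rt; then 1 M HCl, rt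
Reagents that add atoms: chlorotrimethylsilane, C[Si](C)(C)Cl
Why: Silylation of the alkoxide–acetylide dianion followed by selective hydrolysis of the labile O–Si bond masks the terminal alkyne for the Grignard step.

**Step 9**
Reactants: 14 4-(trimethylsilyl)but-3-yn-1-ol
Product: 15 (4-bromobut-1-yn-1-yl)trimethylsilane
Conditions: CBr4, PPh3, CH2Cl2, 0 °C
Reagents that add atoms: carbon tetrabromide, BrC(Br)(Br)Br
Why: Appel bromination of a primary alcohol.

**Step 10**
Reactants: 15 (4-bromobut-1-yn-1-yl)trimethylsilane; 16 but-2-yne-1,4-diol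
Product: 20 (Z)-2-iodo-3-[4-(trimethylsilyl)but-3-yn-1-yl]but-2-ene-1,4-diol, via Grignard reagent 17 (not isolated), via dialkoxide 18 (not isolated), via alkenylmagnesium adduct 19 (not isolated)
Conditions: 15, Mg, THF, rt; 16, i-PrMgCl (2.0 equiv), THF, 0 °C; combine, CuI (20 mol %), 0 → 45 °C; then I2, –40 → 0 °C
Reagents that add atoms: iodine, II
Why: Copper-catalysed anti-carbomagnesiation of the symmetrical butynediol dialkoxide (Duboudin type, no regiochemical issue) and iodinolysis with retention fix the tetrasubstituted alkene with iodine cis to one hydroxymethyl group.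

**Step 11**
Reactants: 20 (Z)-2-iodo-3-[4-(trimethylsilyl)but-3-yn-1-yl]but-2-ene-1,4-diol
Product: 21 3-(hydroxymethyl)-4-[4-(trimethylsilyl)but-3-yn-1-yl]furan-2(5H)-one
Conditions: PdCl2(PPh3)2 (5 mol %), CO (1 atm), K2CO3, THF, 50 °C
Reagents that add atoms: carbon monoxide, [C-]#[O+]
Why: Palladium-catalysed carbonylative lactonisation of a (Z)-3-iodoallylic alcohol, in which the acylpalladium is trapped by the cis hydroxymethyl group to give the butenolide (the geminal hydroxymethyl could only give a four-membered ring).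

**Step 12**
Reactants: 21 3-(hydroxymethyl)-4-[4-(trimethylsilyl)but-3-yn-1-yl]furan-2(5H)-one
Product: 22 4-(but-3-yn-1-yl)-3-(hydroxymethyl)furan-2(5H)-one
Conditions: K2CO3 (0.2 equiv), MeOH, 0 °C; AcOH quench
Reagents that add atoms: none
Why: Base-catalysed methanolysis of the alkynyl C–Si bond, any lactone methanolysis reversing on acidification because only the five-membered lactone can re-form.

**Step 13**
Reactants: 22 4-(but-3-yn-1-yl)-3-(hydroxymethyl)furan-2(5H)-one
Product: 23 4-(but-3-yn-1-yl)-3-{[(triethylsilyl)oxy]methyl}furan-2(5H)-one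
Conditions: TESCl, imidazole, CH2Cl2, 0 °C
Reagents that add atoms: chlorotriethylsilane, CC[Si](Cl)(CC)CC
Why: Standard silylation, because a C13 silyl ether (unlike an acetate) cannot be expelled from the dienolate used in step 15.

**Step 14**
Reactants: 23 4-(but-3-yn-1-yl)-3-{[(triethylsilyl)oxy]methyl}furan-2(5H)-one
Product: 24 {[4-(but-3-yn-1-yl)-3-{[(triethylsilyl)oxy]methyl}furan-2-yl]oxy}(tert-butyl)dimethylsilane (east fragment)
Conditions: TBSOTf, Et3N, CH2Cl2, 0 °C
Reagents that add atoms: tert-butyldimethylsilyl trifluoromethanesulfonate, CC(C)(C)[Si](C)(C)OS(=O)(=O)C(F)(F)F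
Why: Soft enolisation and O-silylation of the butenolide gives the aromatic 2-silyloxyfuran.

**Step 15**
Reactants: 24 {[4-(but-3-yn-1-yl)-3-{[(triethylsilyl)oxy]methyl}furan-2-yl]oxy}(tert-butyl)dimethylsilane; 11 tert-butyl{[(3S,4Z)-5-iodo-4-methyl-3-[(triethylsilyl)oxy]pent-4-en-1-yl]oxy}diphenylsilane
Product: 25 (5R)-4-(but-3-yn-1-yl)-5-[(1Z,3S)-5-[(tert-butyldiphenylsilyl)oxy]-2-methyl-3-[(triethylsilyl)oxy]pent-1-en-1-yl]-3-{[(triethylsilyl)oxy]methyl}furan-2(5H)-one
Conditions: 24 (1.3 equiv), Pd2(dba)3 (2.5 mol %), DTBM-SEGPHOS (6 mol %, enantiomer that gives 6R), LiOAc (2 equiv), PhCF3/DMF (9:1), 40 °C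
Reagents that add atoms: none
Why: Proposed new method: enantioselective palladium-catalysed γ-alkenylation of a 2-silyloxyfuran with a Z-alkenyl iodide, reasoned as oxidative addition of zerovalent palladium into the C–I bond with retention of the Z geometry, iodide/acetate exchange, acetate-assisted Si-to-Pd transmetalation to a palladium dienolate bound at furan C5 (C6 of the target) and C–C reductive elimination there, the only site that restores the conjugated butenolide, with the bulky chiral bisphosphine choosing the face of the planar furanolate to set 6R and the neutral acetate conditions sparing the acidic γ-hydrogen; the closest known reaction types are the palladium-catalysed γ-arylation of butenolide dienolates and the enantioselective palladium-catalysed α-arylation and α-alkenylation of silyl ketene acetals.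

**Step 16**
Reactants: 25 (5R)-4-(but-3-yn-1-yl)-5-[(1Z,3S)-5-[(tert-butyldiphenylsilyl)oxy]-2-methyl-3-[(triethylsilyl)oxy]pent-1-en-1-yl]-3-{[(triethylsilyl)oxy]methyl}furan-2(5H)-one
Product: 27 [(5R)-5-[(1Z,3S)-3-acetoxy-5-[(tert-butyldiphenylsilyl)oxy]-2-methylpent-1-en-1-yl]-4-(but-3-yn-1-yl)-2-oxo-2,5-dihydrofuran-3-yl]methyl acetate, via diol 26 (not isolated)
Conditions: PPTS (0.2 equiv), MeOH/CH2Cl2, 0 °C → rt; concentrate; then Ac2O, pyridine, DMAP (5 mol %), CH2Cl2, 0 °C
Reagents that add atoms: acetic anhydride, CC(=O)OC(C)=O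
Why: Acid-catalysed methanolysis cleaves both triethylsilyl ethers but not the TBDPS ether, and DMAP-catalysed acetylation caps the C3 and C13 hydroxyls under conditions too weakly basic to epimerise C6.

**Step 17**
Reactants: 27 [(5R)-5-[(1Z,3S)-3-acetoxy-5-[(tert-butyldiphenylsilyl)oxy]-2-methylpent-1-en-1-yl]-4-(but-3-yn-1-yl)-2-oxo-2,5-dihydrofuran-3-yl]methyl acetate
Product: 29 [(5R)-5-[(1Z,3S)-3-acetoxy-5-[(tert-butyldiphenylsilyl)oxy]-2-methylpent-1-en-1-yl]-4-(3-iodobut-3-en-1-yl)-2-oxo-2,5-dihydrofuran-3-yl]methyl acetate, via iodoalkenylborane 28 (not isolated)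
Conditions: B-iodo-9-BBN (1.5 equiv), CH2Cl2, –20 → 0 °C; then AcOH, 0 °C; aq. NaHCO3
Reagents that add atoms: B-iodo-9-borabicyclo[3.3.1]nonane, IB1C2CCCC1CCC2
Why: Markovnikov hydroiodination by syn-haloboration of the terminal alkyne (Hara–Suzuki) and protodeboronation with acetic acid, at a temperature where internal alkenes, esters and silyl ethers do not react.

**Step 18**
Reactants: 29 [(5R)-5-[(1Z,3S)-3-acetoxy-5-[(tert-butyldiphenylsilyl)oxy]-2-methylpent-1-en-1-yl]-4-(3-iodobut-3-en-1-yl)-2-oxo-2,5-dihydrofuran-3-yl]methyl acetate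
Product: 30 [(5R)-5-[(1Z,3S)-3-acetoxy-5-hydroxy-2-methylpent-1-en-1-yl]-4-(3-iodobut-3-en-1-yl)-2-oxo-2,5-dihydrofuran-3-yl]methyl acetate
Conditions: HF·pyridine, pyridine, THF, 0 °C → rt
Reagents that add atoms: none
Why: Fluoride cleavage of the primary silyl ether under buffered acidic conditions that leave the acetates, the iodoalkene and the epimerisable C6 alone.

**Step 19**
Reactants: 30 [(5R)-5-[(1Z,3S)-3-acetoxy-5-hydroxy-2-methylpent-1-en-1-yl]-4-(3-iodobut-3-en-1-yl)-2-oxo-2,5-dihydrofuran-3-yl]methyl acetate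
Product: 31 [(5R)-5-[(1Z,3S)-3-acetoxy-2-methyl-5-oxopent-1-en-1-yl]-4-(3-iodobut-3-en-1-yl)-2-oxo-2,5-dihydrofuran-3-yl]methyl acetate
Conditions: Dess–Martin periodinane (1.5 equiv), CH2Cl2, 0 °C → rt; filtered and used crude
Reagents that add atoms: none
Why: Dess–Martin oxidation without added base, so that the β-acetoxy aldehyde does not eliminate the C3 acetate before it is cyclised.

**Step 20**
Reactants: 31 [(5R)-5-[(1Z,3S)-3-acetoxy-2-methyl-5-oxopent-1-en-1-yl]-4-(3-iodobut-3-en-1-yl)-2-oxo-2,5-dihydrofuran-3-yl]methyl acetate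
Product: 33 (1R,3S,6R,4Z)-3,13-diacetoxy-1-hydroxygermacra-4,7(11),10(14)-trien-12,6-olide (CNP0227830.1), via trimethylsilyl ether 32 (not isolated)
Conditions: CrCl2 (20 mol %), (S)-N-[2-(4-isopropyl-4,5-dihydrooxazol-2-yl)-6-methylphenyl]methanesulfonamide (22 mol %), proton sponge (22 mol %), NiCl2(2,9-dimethyl-1,10-phenanthroline) (5 mol %), Mn (3 equiv), TMSCl (2.5 equiv), LiCl (3 equiv), MeCN, rt, 31 added over 12 h (2 mM); then 0.5 M citric acid, THF
Reagents that add atoms: none
Why: Nickel/chromium-catalysed Nozaki–Hiyama–Kishi macrocyclisation (Fürstner/Kishi catalytic variant) forms C1–C10 and the ten-membered ring, the chiral chromium–sulfonamide complex directing the alkenyl group to the Si face of the aldehyde to give 1R, and the silylated product is hydrolysed on work-up.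

## Compound list

1 | methyl 3-hydroxypropanoate | COC(=O)CCO | starting material
2 | methyl 3-[(tert-butyldiphenylsilyl)oxy]propanoate | COC(=O)CCO[Si](c1ccccc1)(c1ccccc1)C(C)(C)C | intermediate
3 | 3-[(tert-butyldiphenylsilyl)oxy]-N-methoxy-N-methylpropanamide | CON(C)C(=O)CCO[Si](c1ccccc1)(c1ccccc1)C(C)(C)C | intermediate
4 | ethynyltrimethylsilane | C#C[Si](C)(C)C | starting material
5 | lithium (trimethylsilyl)acetylide | [Li]C#C[Si](C)(C)C | intermediate
6 | 5-[(tert-butyldiphenylsilyl)oxy]-1-(trimethylsilyl)pent-1-yn-3-one | C[Si](C)(C)C#CC(=O)CCO[Si](c1ccccc1)(c1ccccc1)C(C)(C)C | intermediate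
7 | (S)-5-[(tert-butyldiphenylsilyl)oxy]-1-(trimethylsilyl)pent-1-yn-3-ol | C[Si](C)(C)C#C[C@@H](O)CCO[Si](c1ccccc1)(c1ccccc1)C(C)(C)C | intermediate
8 | (S)-5-[(tert-butyldiphenylsilyl)oxy]pent-1-yn-3-ol | C#C[C@@H](O)CCO[Si](c1ccccc1)(c1ccccc1)C(C)(C)C | intermediate
9 | (S,Z)-{3-[(bromomagnesio)oxy]-5-[(tert-butyldiphenylsilyl)oxy]-2-methylpent-1-en-1-yl}magnesium bromide | Br[Mg]/C=C(/C)[C@@H](O[Mg]Br)CCO[Si](c1ccccc1)(c1ccccc1)C(C)(C)C | intermediate
10 | (S,Z)-5-[(tert-butyldiphenylsilyl)oxy]-1-iodo-2-methylpent-1-en-3-ol | I/C=C(/C)[C@@H](O)CCO[Si](c1ccccc1)(c1ccccc1)C(C)(C)C | intermediate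
11 | tert-butyl{[(3S,4Z)-5-iodo-4-methyl-3-[(triethylsilyl)oxy]pent-4-en-1-yl]oxy}diphenylsilane (west fragment) | I/C=C(/C)[C@@H](O[Si](CC)(CC)CC)CCO[Si](c1ccccc1)(c1ccccc1)C(C)(C)C | intermediate
12 | but-3-yn-1-ol | C#CCCO | starting material
13 | trimethyl{[4-(trimethylsilyl)but-3-yn-1-yl]oxy}silane | C[Si](C)(C)C#CCCO[Si](C)(C)C | intermediate
14 | 4-(trimethylsilyl)but-3-yn-1-ol | C[Si](C)(C)C#CCCO | intermediate
15 | (4-bromobut-1-yn-1-yl)trimethylsilane | C[Si](C)(C)C#CCCBr | intermediate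
16 | but-2-yne-1,4-diol | OCC#CCO | starting material
17 | [4-(trimethylsilyl)but-3-yn-1-yl]magnesium bromide | C[Si](C)(C)C#CCC[Mg]Br | intermediate
18 | bis(chloromagnesium) but-2-yne-1,4-diolate | Cl[Mg]OCC#CCO[Mg]Cl | intermediate
19 | alkenylmagnesium bromide from anti-addition of 17 to 18 (butynyl chain trans to magnesium, both oxygens as chloromagnesium alkoxides) | C[Si](C)(C)C#CCC/C(CO[Mg]Cl)=C(/[Mg]Br)CO[Mg]Cl | intermediate
20 | (Z)-2-iodo-3-[4-(trimethylsilyl)but-3-yn-1-yl]but-2-ene-1,4-diol | C[Si](C)(C)C#CCC/C(CO)=C(/I)CO | intermediate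
21 | 3-(hydroxymethyl)-4-[4-(trimethylsilyl)but-3-yn-1-yl]furan-2(5H)-one | C[Si](C)(C)C#CCCC1=C(CO)C(=O)OC1 | intermediate
22 | 4-(but-3-yn-1-yl)-3-(hydroxymethyl)furan-2(5H)-one | C#CCCC1=C(CO)C(=O)OC1 | intermediate
23 | 4-(but-3-yn-1-yl)-3-{[(triethylsilyl)oxy]methyl}furan-2(5H)-one | C#CCCC1=C(CO[Si](CC)(CC)CC)C(=O)OC1 | intermediate
24 | {[4-(but-3-yn-1-yl)-3-{[(triethylsilyl)oxy]methyl}furan-2-yl]oxy}(tert-butyl)dimethylsilane (east fragment) | C#CCCc1coc(O[Si](C)(C)C(C)(C)C)c1CO[Si](CC)(CC)CC | intermediate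
25 | (5R)-4-(but-3-yn-1-yl)-5-[(1Z,3S)-5-[(tert-butyldiphenylsilyl)oxy]-2-methyl-3-[(triethylsilyl)oxy]pent-1-en-1-yl]-3-{[(triethylsilyl)oxy]methyl}furan-2(5H)-one | C#CCCC1=C(CO[Si](CC)(CC)CC)C(=O)O[C@@H]1/C=C(/C)[C@@H](O[Si](CC)(CC)CC)CCO[Si](c1ccccc1)(c1ccccc1)C(C)(C)C | intermediate
26 | (5R)-4-(but-3-yn-1-yl)-5-[(1Z,3S)-5-[(tert-butyldiphenylsilyl)oxy]-3-hydroxy-2-methylpent-1-en-1-yl]-3-(hydroxymethyl)furan-2(5H)-one | C#CCCC1=C(CO)C(=O)O[C@@H]1/C=C(/C)[C@@H](O)CCO[Si](c1ccccc1)(c1ccccc1)C(C)(C)C | intermediate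
27 | [(5R)-5-[(1Z,3S)-3-acetoxy-5-[(tert-butyldiphenylsilyl)oxy]-2-methylpent-1-en-1-yl]-4-(but-3-yn-1-yl)-2-oxo-2,5-dihydrofuran-3-yl]methyl acetate | C#CCCC1=C(COC(C)=O)C(=O)O[C@@H]1/C=C(/C)[C@@H](OC(C)=O)CCO[Si](c1ccccc1)(c1ccccc1)C(C)(C)C | intermediate
28 | B-[(Z)-2-iodoalk-1-en-1-yl]-9-BBN adduct of 27 (boron on the terminal carbon, cis to iodine) | I/C(=C\B1C2CCCC1CCC2)CCC1=C(COC(C)=O)C(=O)O[C@@H]1/C=C(/C)[C@@H](OC(C)=O)CCO[Si](c1ccccc1)(c1ccccc1)C(C)(C)C | intermediate
29 | [(5R)-5-[(1Z,3S)-3-acetoxy-5-[(tert-butyldiphenylsilyl)oxy]-2-methylpent-1-en-1-yl]-4-(3-iodobut-3-en-1-yl)-2-oxo-2,5-dihydrofuran-3-yl]methyl acetate | C=C(I)CCC1=C(COC(C)=O)C(=O)O[C@@H]1/C=C(/C)[C@@H](OC(C)=O)CCO[Si](c1ccccc1)(c1ccccc1)C(C)(C)C | intermediate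
30 | [(5R)-5-[(1Z,3S)-3-acetoxy-5-hydroxy-2-methylpent-1-en-1-yl]-4-(3-iodobut-3-en-1-yl)-2-oxo-2,5-dihydrofuran-3-yl]methyl acetate | C=C(I)CCC1=C(COC(C)=O)C(=O)O[C@@H]1/C=C(/C)[C@@H](OC(C)=O)CCO | intermediate
31 | [(5R)-5-[(1Z,3S)-3-acetoxy-2-methyl-5-oxopent-1-en-1-yl]-4-(3-iodobut-3-en-1-yl)-2-oxo-2,5-dihydrofuran-3-yl]methyl acetate | C=C(I)CCC1=C(COC(C)=O)C(=O)O[C@@H]1/C=C(/C)[C@@H](OC(C)=O)CC=O | intermediate
32 | 1-O-trimethylsilyl ether of 33 | C=C1CCC2=C(COC(C)=O)C(=O)O[C@@H]2/C=C(/C)[C@@H](OC(C)=O)C[C@H]1O[Si](C)(C)C | intermediate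
33 | (1R,3S,6R,4Z)-3,13-diacetoxy-1-hydroxygermacra-4,7(11),10(14)-trien-12,6-olide (CNP0227830.1) | C=C1CCC2=C(COC(C)=O)C(=O)O[C@@H]2/C=C(/C)[C@@H](OC(C)=O)C[C@H]1O | target

## Step count and risks

Total: 20 steps (7 for the west fragment, 7 for the east fragment, 6 after their union). Longest linear sequence: 13 steps (1–7 then 15–20; the east branch 8–14 then 15–20 is equally long).

**Step 15 (the proposed new coupling).** It has no direct precedent. It could fail through α- instead of γ-attack, poor face selectivity at C6, slow transmetalation of the hindered silyloxyfuran, or interference by the free terminal alkyne. The fallback uses known chemistry, sets out from 11 and returns at 25. Iodine–lithium exchange on 11 (t-BuLi, Et2O, –78 °C) and formylation with DMF give the (S,Z)-enal F1. Zinc–ProPhenol alkynylation of F1 with triethyl(prop-2-yn-1-yloxy)silane (Me2Zn, toluene, 0 °C, ProPhenol enantiomer that gives the 6R carbinol) gives the (6R)-enynol F2. Its chloromagnesium alkoxide (i-PrMgCl) undergoes CuI-catalysed anti-carbomagnesiation with Grignard reagent 17 (made from 15) and the alkenylmagnesium is quenched with CO2; mild acid work-up closes the silylalkynyl butenolide F3. AgNO3/2,6-lutidine in aqueous acetone removes the alkynyl silyl group to give 25.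

**Step 17 (late-stage haloboration).** The Lewis-acidic iodoborane may attack the allylic acetates or the butenolide before it adds to the alkyne. The fallback sets out from 27 and returns at 29. Markovnikov hydrostannation with [Cp*Ru(MeCN)3]PF6 (5 mol %) and Bu3SnH in CH2Cl2 gives the 2-stannyl-1-alkene F4. Iododestannylation with I2 in CH2Cl2 at 0 °C gives 29.

**Step 20 (macrocyclisation).** The ten-membered ring may close in low yield, the β-acetoxy aldehyde may eliminate, or C1 may come out with the wrong or mixed configuration if ring strain overrides the chiral chromium complex. The fallback sets out from 31 and returns at 33. Cyclisation under plain CrCl2/NiCl2 (DMSO/THF, high dilution) is accepted whatever its sense and gives the 1S alcohol F5 or its mixture with 33. Dess–Martin oxidation gives the cross-conjugated enone F6. Reagent-controlled reduction with (S)-Me-CBS and catecholborane (toluene, –78 °C; the alkenyl group acts as the large substituent) gives the 1R alcohol 33.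

## Further compounds

F1 | step 15 | (2Z,4S)-6-[(tert-butyldiphenylsilyl)oxy]-3-methyl-4-[(triethylsilyl)oxy]hex-2-enal | O=C/C=C(/C)[C@@H](O[Si](CC)(CC)CC)CCO[Si](c1ccccc1)(c1ccccc1)C(C)(C)C
F2 | step 15 | (4R,5Z,7S)-9-[(tert-butyldiphenylsilyl)oxy]-6-methyl-1,7-bis[(triethylsilyl)oxy]non-5-en-2-yn-4-ol | CC[Si](CC)(CC)OCC#C[C@H](O)/C=C(/C)[C@@H](O[Si](CC)(CC)CC)CCO[Si](c1ccccc1)(c1ccccc1)C(C)(C)C
F3 | step 15 | (5R)-5-[(1Z,3S)-5-[(tert-butyldiphenylsilyl)oxy]-2-methyl-3-[(triethylsilyl)oxy]pent-1-en-1-yl]-3-{[(triethylsilyl)oxy]methyl}-4-[4-(trimethylsilyl)but-3-yn-1-yl]furan-2(5H)-one | C[Si](C)(C)C#CCCC1=C(CO[Si](CC)(CC)CC)C(=O)O[C@@H]1/C=C(/C)[C@@H](O[Si](CC)(CC)CC)CCO[Si](c1ccccc1)(c1ccccc1)C(C)(C)C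
F4 | step 17 | [(5R)-5-[(1Z,3S)-3-acetoxy-5-[(tert-butyldiphenylsilyl)oxy]-2-methylpent-1-en-1-yl]-2-oxo-4-[3-(tributylstannyl)but-3-en-1-yl]-2,5-dihydrofuran-3-yl]methyl acetate | C=C(CCC1=C(COC(C)=O)C(=O)O[C@@H]1/C=C(/C)[C@@H](OC(C)=O)CCO[Si](c1ccccc1)(c1ccccc1)C(C)(C)C)[Sn](CCCC)(CCCC)CCCC
F5 | step 20 | (1S,3S,6R,4Z)-3,13-diacetoxy-1-hydroxygermacra-4,7(11),10(14)-trien-12,6-olide (C1 epimer of 33) | C=C1CCC2=C(COC(C)=O)C(=O)O[C@@H]2/C=C(/C)[C@@H](OC(C)=O)C[C@@H]1O
F6 | step 20 | (3S,6R,4Z)-3,13-diacetoxy-1-oxogermacra-4,7(11),10(14)-trien-12,6-olide | C=C1CCC2=C(COC(C)=O)C(=O)O[C@@H]2/C=C(/C)[C@@H](OC(C)=O)CC1=O
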